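**Retrosynthetic overview**

1. The target is the 7-O-ether of 5,7-dihydroxycoumarin with a (2E,6E)-farnesyl chain that carries a (9R,10S)-9,10,11-triol. The last disconnections are an isopropylidene acetal on the C9/C10 oxygens and the C1–O(aryl) bond (Mitsunobu reaction with the bought coumarin). Ring A (benzene) and ring B (pyranone) are therefore never built; the only ring the route carries is a temporary 1,3-dioxolane, present from the chiral starting material and opened in the last step.
2. Key disconnection: C7–C8, the bond between the methyl-bearing sp2 carbon of the C6=C7 alkene and the CH2 next to the C9 carbinol. Both carbons are made electrophilic (alkenyl iodide and alkyl iodide) and are joined by a nickel-catalysed reductive cross-electrophile coupling.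
3. Enabling feature: C8 is a CH2 flanked by the C9–O bond, so C8–C11 with its threo-9,10-diol and C11 carbinol is the four-carbon skeleton of D-tartaric acid (C8 is a reduced carboxyl carbon). The trans-4,5-disubstituted dioxolane ring on C9/C10 lets a C8 radical form without loss of the β-oxygen. C7 carries a methyl group on an E-alkene, which is the outcome of syn hydrozirconation of a 2-alkyne.
4. Fragment A (C1–C7): geranyl acetate → cleavage of the 6,7-alkene → alkyne homologation and methylation → hydrozirconation–iodination. Fragment B (C8–C12): dimethyl 2,3-O-isopropylidene-D-tartrate → mono-reduction → MeMgBr → iodide.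

Key step: step 10

Remark: chain carbons are numbered C1 (OCH2) to C12 as in farnesol. Geranyl acetate, dimethyl 2,3-O-isopropylidene-D-tartrate and 5,7-dihydroxycoumarin are taken as commercial. The oxirane CH of 2 (carbinol CH of 3) is racemic, which has no consequence because this carbon becomes the aldehyde carbon of 4.

**Route**

Step 1
Reactants: 1 geranyl acetate
Product: 2 (2E)-5-(3,3-dimethyloxiran-2-yl)-3-methylpent-2-en-1-yl acetate (6,7-epoxygeranyl acetate; racemic at the oxirane CH)
Conditions: mCPBA (1.0 equiv), NaHCO3, CH2Cl2, 0 °C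
Reagents that add atoms: mCPBA, OOC(=O)c1cccc(Cl)c1
Why: The Prilezhaev epoxidation is electrophilic and should select the electron-rich distal 6,7-alkene over the 2,3-alkene that is deactivated by the allylic acetate, and the new stereocentre is destroyed in step 2.

Step 2
Reactants: 2 6,7-epoxygeranyl acetate
Product: 4 (2E)-3-methyl-6-oxohex-2-en-1-yl acetate, via diol 3 (not isolated)
Conditions: HIO4·2H2O, THF/Et2O, 0 °C → rt
Reagents that add atoms: none
Why: Periodic acid hydrolyses the epoxide to the vicinal diol (water enters at the tertiary carbon) and cleaves it in a Malaprade glycol cleavage, so the former epoxide oxygen stays on C6 as the aldehyde oxygen while the isopropylidene end leaves as acetone.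

Step 3
Reactants: 4 (2E)-3-methyl-6-oxohex-2-en-1-yl acetate
Product: 6 (2E)-3-methylhept-2-en-6-yn-1-ol, via alkyne acetate 5 (not isolated)
Conditions: dimethyl (1-diazo-2-oxopropyl)phosphonate, K2CO3, MeOH, 0 °C → rt
Reagents that add atoms: dimethyl (1-diazo-2-oxopropyl)phosphonate (Ohira–Bestmann reagent), CC(=O)C(=[N+]=[N-])P(=O)(OC)OC
Why: The Seyferth–Gilbert homologation with the Ohira–Bestmann reagent converts the enolisable aldehyde into the terminal alkyne under mild K2CO3/MeOH conditions, which also methanolyse the allylic acetate in the same flask.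

Step 4
Reactants: 6 (2E)-3-methylhept-2-en-6-yn-1-ol
Product: 7 tert-butyl(dimethyl){[(2E)-3-methylhept-2-en-6-yn-1-yl]oxy}silane
Conditions: TBSCl, imidazole, CH2Cl2, rt
Reagents that add atoms: tert-butyl(chloro)dimethylsilane (TBSCl), CC(C)(C)[Si](C)(C)Cl
Why: Imidazole-promoted O-silylation masks the allylic alcohol against the organolithium, zirconium hydride and low-valent nickel chemistry that follows.

Step 5
Reactants: 7 tert-butyl(dimethyl){[(2E)-3-methylhept-2-en-6-yn-1-yl]oxy}silane
Product: 9 tert-butyl(dimethyl){[(2E)-3-methyloct-2-en-6-yn-1-yl]oxy}silane, via lithium acetylide 8 (not isolated)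
Conditions: n-BuLi, THF, −78 °C; then MeI, −78 °C → rt
Reagents that add atoms: iodomethane, CI
Why: Deprotonation of the terminal alkyne and SN2 alkylation of the lithium acetylide with MeI gives the 2-alkyne, with the silyl ether and the trisubstituted alkene inert to both reagents.

Step 6
Reactants: 9 tert-butyl(dimethyl){[(2E)-3-methyloct-2-en-6-yn-1-yl]oxy}silane
Product: 11 tert-butyl{[(2E,6E)-7-iodo-3-methylocta-2,6-dien-1-yl]oxy}dimethylsilane, via alkenylzirconocene chloride 10 (not isolated)
Conditions: Cp2Zr(H)Cl (2.5 equiv), THF, 50 °C; then I2, THF, 0 °C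
Reagents that add atoms: iodine, II
Why: Hydrozirconation is a syn addition, and with excess Cp2Zr(H)Cl at 50 °C the regioisomeric alkenylzirconocenes should equilibrate to the one with zirconium on the less hindered methyl-bearing carbon C7, so that iodinolysis with retention places iodine on C7 and fixes the 6E geometry.

Step 7
Reactants: 12 dimethyl (4S,5S)-2,2-dimethyl-1,3-dioxolane-4,5-dicarboxylate (dimethyl 2,3-O-isopropylidene-D-tartrate)
Product: 13 methyl (4S,5R)-5-(hydroxymethyl)-2,2-dimethyl-1,3-dioxolane-4-carboxylate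
Conditions: NaBH4 (0.6 equiv), MeOH, 0 °C → rt
Reagents that add atoms: none
Why: Borohydride reduction of one of the two homotopic α-alkoxy esters (activated towards NaBH4 by the α-oxygen) with a deficit of hydride should stop mainly at the hydroxy ester, and neither stereocentre, both of which come from D-tartaric acid, is touched.

Step 8
Reactants: 13 methyl (4S,5R)-5-(hydroxymethyl)-2,2-dimethyl-1,3-dioxolane-4-carboxylate
Product: 15 2-[(4S,5R)-5-(hydroxymethyl)-2,2-dimethyl-1,3-dioxolan-4-yl]propan-2-ol, via methyl ketone 14 (not isolated)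
Conditions: MeMgBr (3.5 equiv), THF, 0 °C → rt
Reagents that add atoms: methylmagnesium bromide, C[Mg]Br
Why: Double Grignard addition to the ester through the methyl ketone builds the C11 tertiary carbinol, one equivalent of reagent being spent on the free hydroxyl.

Step 9
Reactants: 15 2-[(4S,5R)-5-(hydroxymethyl)-2,2-dimethyl-1,3-dioxolan-4-yl]propan-2-ol
Product: 16 2-[(4S,5S)-5-(iodomethyl)-2,2-dimethyl-1,3-dioxolan-4-yl]propan-2-ol
Conditions: I2, PPh3, imidazole, CH2Cl2, 0 °C → rt
Reagents that add atoms: iodine, II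
Why: The Appel-type iodination (Garegg–Samuelsson conditions) converts only the primary alcohol, because the tertiary alcohol gives no displaceable oxyphosphonium ion and its closure onto C8 would need a strained trans-fused bicyclic oxolane.

Step 10
Reactants: 11 tert-butyl{[(2E,6E)-7-iodo-3-methylocta-2,6-dien-1-yl]oxy}dimethylsilane; 16 2-[(4S,5S)-5-(iodomethyl)-2,2-dimethyl-1,3-dioxolan-4-yl]propan-2-ol
Product: 17 2-[(4S,5R)-5-[(2E,6E)-8-{[tert-butyl(dimethyl)silyl]oxy}-2,6-dimethylocta-2,6-dien-1-yl]-2,2-dimethyl-1,3-dioxolan-4-yl]propan-2-ol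
Conditions: NiBr2(dme) (10 mol %), 4,4'-di-tert-butyl-2,2'-bipyridine (10 mol %), Mn powder (3 equiv), NaI (0.5 equiv), DMA, 25 °C; 16 in 1.5-fold excess
Reagents that add atoms: none
Why: Mn reduces the divalent nickel precatalyst to a zerovalent bipyridine complex that inserts into the C7–I bond of 11 with retention of the 6E geometry, while a monovalent nickel iodide abstracts the iodine atom of 16 to give the primary C8 radical; capture of this radical by the alkenylnickel gives a trivalent alkyl(alkenyl)nickel species that forms the C7–C8 bond by fast reductive elimination. The closest known reaction type is the nickel-catalysed reductive cross-electrophile coupling of alkenyl halides with unactivated primary alkyl iodides, which accepts iodides that carry a β-oxygen. No ring is closed and no stereocentre is formed: C9 and C10 are spectators because the radical sits on C8, and the C6=C7 geometry is carried over from 11. The step needs cross- over homo-coupling, which the different activation modes of the sp2 iodide (two-electron oxidative addition) and the sp3 iodide (halogen-atom abstraction) together with the excess of 16 should secure. It also needs C–C bond formation to outrun loss of the β-oxygen, which is secured by the radical pathway (a β-alkoxyalkyl radical does not fragment, and with Mn no alkylzinc forms that could eliminate) and by the trans-dioxolane that holds the C9–O bond in a ring.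

Step 11
Reactants: 17 2-[(4S,5R)-5-[(2E,6E)-8-{[tert-butyl(dimethyl)silyl]oxy}-2,6-dimethylocta-2,6-dien-1-yl]-2,2-dimethyl-1,3-dioxolan-4-yl]propan-2-ol
Product: 18 (2E,6E)-8-[(4R,5S)-5-(2-hydroxypropan-2-yl)-2,2-dimethyl-1,3-dioxolan-4-yl]-3,7-dimethylocta-2,6-dien-1-ol
Conditions: TBAF, THF, 0 °C → rt
Reagents that add atoms: none
Why: Fluoride-mediated desilylation, driven by the strength of the Si–F bond, frees the primary allylic alcohol and leaves the acetal and the tertiary alcohol untouched.

Step 12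
Reactants: 18 (2E,6E)-8-[(4R,5S)-5-(2-hydroxypropan-2-yl)-2,2-dimethyl-1,3-dioxolan-4-yl]-3,7-dimethylocta-2,6-dien-1-ol; 19 5,7-dihydroxycoumarin (5,7-dihydroxy-2H-chromen-2-one)
Product: 20 5-hydroxy-7-{[(2E,6E)-8-[(4R,5S)-5-(2-hydroxypropan-2-yl)-2,2-dimethyl-1,3-dioxolan-4-yl]-3,7-dimethylocta-2,6-dien-1-yl]oxy}-2H-chromen-2-one
Conditions: 19 (2 equiv), PPh3, DIAD, THF, 0 °C → rt
Reagents that add atoms: none
Why: In this Mitsunobu etherification the primary allylic C1 is displaced in an SN2 step (the tertiary alcohol cannot react), and the unhindered 7-hydroxyl, which is para-conjugated through C4a and the C3=C4 bond to the lactone carbonyl, should react in preference to the 5-hydroxyl that is crowded by the peri C4–H, while the excess of 19 disfavours double alkylation.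

Step 13
Reactants: 20 5-hydroxy-7-{[(2E,6E)-8-[(4R,5S)-5-(2-hydroxypropan-2-yl)-2,2-dimethyl-1,3-dioxolan-4-yl]-3,7-dimethylocta-2,6-dien-1-yl]oxy}-2H-chromen-2-one
Product: 21 5-hydroxy-7-{[(2E,6E,9R,10S)-9,10,11-trihydroxy-3,7,11-trimethyldodeca-2,6-dien-1-yl]oxy}-2H-chromen-2-one (target)
Conditions: AcOH/H2O (4:1), 40 °C
Reagents that add atoms: none
Why: Mild aqueous acid hydrolysis of the isopropylidene acetal releases the 9,10-diol without breaking either C–O bond (9R,10S retained), and dilute acetic acid should be too weak to ionise the allylic aryl ether.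

**Compound list**

1 | geranyl acetate, (2E)-3,7-dimethylocta-2,6-dien-1-yl acetate | CC(=O)OC/C=C(\C)CCC=C(C)C | starting material
2 | (2E)-5-(3,3-dimethyloxiran-2-yl)-3-methylpent-2-en-1-yl acetate (racemic at the oxirane CH) | CC(=O)OC/C=C(\C)CCC1OC1(C)C | intermediate
3 | (2E)-6,7-dihydroxy-3,7-dimethyloct-2-en-1-yl acetate (racemic; not isolated) | CC(=O)OC/C=C(\C)CCC(O)C(C)(C)O | intermediate
4 | (2E)-3-methyl-6-oxohex-2-en-1-yl acetate | CC(=O)OC/C=C(\C)CCC=O | intermediate
5 | (2E)-3-methylhept-2-en-6-yn-1-yl acetate (not isolated) | CC(=O)OC/C=C(\C)CCC#C | intermediate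
6 | (2E)-3-methylhept-2-en-6-yn-1-ol | OC/C=C(\C)CCC#C | intermediate
7 | tert-butyl(dimethyl){[(2E)-3-methylhept-2-en-6-yn-1-yl]oxy}silane | CC(C)(C)[Si](C)(C)OC/C=C(\C)CCC#C | intermediate
8 | lithium acetylide of 7 (not isolated) | CC(C)(C)[Si](C)(C)OC/C=C(\C)CCC#C[Li] | intermediate
9 | tert-butyl(dimethyl){[(2E)-3-methyloct-2-en-6-yn-1-yl]oxy}silane | CC(C)(C)[Si](C)(C)OC/C=C(\C)CCC#CC | intermediate
10 | chlorobis(cyclopentadienyl)[(2E,6E)-8-{[tert-butyl(dimethyl)silyl]oxy}-6-methylocta-2,6-dien-2-yl]zirconium (not isolated; cyclopentadienyl rings drawn σ-bonded) | CC(C)(C)[Si](C)(C)OC/C=C(\C)CC/C=C(\C)[Zr](Cl)(C1C=CC=C1)C1C=CC=C1 | intermediate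
11 | tert-butyl{[(2E,6E)-7-iodo-3-methylocta-2,6-dien-1-yl]oxy}dimethylsilane | CC(C)(C)[Si](C)(C)OC/C=C(\C)CC/C=C(\C)I | intermediate
12 | dimethyl (4S,5S)-2,2-dimethyl-1,3-dioxolane-4,5-dicarboxylate | COC(=O)[C@H]1OC(C)(C)O[C@@H]1C(=O)OC | starting material
13 | methyl (4S,5R)-5-(hydroxymethyl)-2,2-dimethyl-1,3-dioxolane-4-carboxylate | OC[C@H]1OC(C)(C)O[C@@H]1C(=O)OC | intermediate
14 | 1-[(4S,5R)-5-(hydroxymethyl)-2,2-dimethyl-1,3-dioxolan-4-yl]ethan-1-one (not isolated) | OC[C@H]1OC(C)(C)O[C@@H]1C(C)=O | intermediate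
15 | 2-[(4S,5R)-5-(hydroxymethyl)-2,2-dimethyl-1,3-dioxolan-4-yl]propan-2-ol | OC[C@H]1OC(C)(C)O[C@@H]1C(C)(C)O | intermediate
16 | 2-[(4S,5S)-5-(iodomethyl)-2,2-dimethyl-1,3-dioxolan-4-yl]propan-2-ol | IC[C@H]1OC(C)(C)O[C@@H]1C(C)(C)O | intermediate
17 | 2-[(4S,5R)-5-[(2E,6E)-8-{[tert-butyl(dimethyl)silyl]oxy}-2,6-dimethylocta-2,6-dien-1-yl]-2,2-dimethyl-1,3-dioxolan-4-yl]propan-2-ol | CC(C)(C)[Si](C)(C)OC/C=C(\C)CC/C=C(\C)C[C@H]1OC(C)(C)O[C@@H]1C(C)(C)O | intermediate
18 | (2E,6E)-8-[(4R,5S)-5-(2-hydroxypropan-2-yl)-2,2-dimethyl-1,3-dioxolan-4-yl]-3,7-dimethylocta-2,6-dien-1-ol | OC/C=C(\C)CC/C=C(\C)C[C@H]1OC(C)(C)O[C@@H]1C(C)(C)O | intermediate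
19 | 5,7-dihydroxycoumarin (5,7-dihydroxy-2H-chromen-2-one) | Oc1cc(O)c2ccc(=O)oc2c1 | starting material
20 | 5-hydroxy-7-{[(2E,6E)-8-[(4R,5S)-5-(2-hydroxypropan-2-yl)-2,2-dimethyl-1,3-dioxolan-4-yl]-3,7-dimethylocta-2,6-dien-1-yl]oxy}-2H-chromen-2-one | C/C(=C\COc1cc(O)c2ccc(=O)oc2c1)CC/C=C(\C)C[C@H]1OC(C)(C)O[C@@H]1C(C)(C)O | intermediate
21 | 5-hydroxy-7-{[(2E,6E,9R,10S)-9,10,11-trihydroxy-3,7,11-trimethyldodeca-2,6-dien-1-yl]oxy}-2H-chromen-2-one | C/C(=C\COc1cc(O)c2ccc(=O)oc2c1)CC/C=C(\C)C[C@@H](O)[C@H](O)C(C)(C)O | target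

**Step count and risks**

Total steps: 13. Longest linear sequence: 10 steps (steps 1–6, then 10–13).

Step 10 (key coupling). The risks are homocoupling of the hindered alkenyl iodide and reductive loss of the β-oxygen from the alkyl partner (ring-opening of the dioxolane) before C–C bond formation. The fallback reverses the polarity of C7; it sets out from 13 and 11 and comes back to the route at 17. Alcohol 13 would be converted with Tf2O and pyridine (CH2Cl2, −78 °C) into the primary triflate methyl (4S,5R)-2,2-dimethyl-5-({[(trifluoromethyl)sulfonyl]oxy}methyl)-1,3-dioxolane-4-carboxylate F1. Iodide 11 would be turned by iodine–lithium exchange (t-BuLi, Et2O, −78 °C) into the alkenyllithium F2 and then with MgBr2·OEt2 into the alkenylmagnesium bromide F3. Under CuBr·SMe2 catalysis (THF, −78 → −30 °C) F3 should displace the triflate of F1 in an SN2 coupling that the ester survives at this temperature, giving methyl (4S,5R)-5-[(2E,6E)-8-{[tert-butyl(dimethyl)silyl]oxy}-2,6-dimethylocta-2,6-dien-1-yl]-2,2-dimethyl-1,3-dioxolane-4-carboxylate F4. MeMgBr (THF, 0 °C) would then add twice, through the methyl ketone F5, to give 17.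

Step 12 (Mitsunobu etherification). The risk is poor discrimination between the two phenols, giving the 5-O-ether or the bis-ether. The fallback builds the pyranone ring after the ether so that the regiochemistry follows from symmetry; it sets out from 18 and comes back at 20. A Mitsunobu reaction of 18 with bought 2,4,6-trihydroxybenzaldehyde (O=Cc1c(O)cc(O)cc1O), in which only the 4-hydroxyl is free of a hydrogen bond to the formyl group, would give the aldehyde 2,6-dihydroxy-4-{[(2E,6E)-8-[(4R,5S)-5-(2-hydroxypropan-2-yl)-2,2-dimethyl-1,3-dioxolan-4-yl]-3,7-dimethylocta-2,6-dien-1-yl]oxy}benzaldehyde F6. Wittig olefination with Ph3P=CHCO2Et (toluene, 60 °C) would give the ethyl (E)-cinnamate F7. Irradiation at 365 nm (MeCN) would isomerise it to the ethyl (Z)-cinnamate F8, which lactonises onto either of the two equivalent ortho-hydroxyls with loss of ethanol to give 20; the remaining ortho-hydroxyl is the 5-OH.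

Step 6 (hydrozirconation–iodination). The risk is incomplete equilibration of the alkenylzirconocenes, which would leak the regioisomer with iodine on C6 into the coupling partner. The fallback fixes the regiochemistry with silicon instead of by equilibration; it sets out from 7 and comes back at 11. Acetylide 8 (from 7 and n-BuLi) would be quenched with TMSCl instead of MeI to give the silylalkyne tert-butyl(dimethyl){[(2E)-3-methyl-7-(trimethylsilyl)hept-2-en-6-yn-1-yl]oxy}silane F9. i-Bu2AlH in heptane at 50 °C adds to 1-silylalkynes with aluminium on the silicon-bearing carbon and with net trans stereochemistry, which would give the α-silyl alkenylalane F10. MeLi would convert it into the lithium alanate F11, which MeI methylates on carbon with retention to the (E)-vinylsilane tert-butyl(dimethyl){[(2E,6E)-3-methyl-7-(trimethylsilyl)octa-2,6-dien-1-yl]oxy}silane F12. Iododesilylation with NIS (MeCN, 0 °C), an ipso substitution with retention, would give 11.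

**Further compounds**

F1 | step 10 | methyl (4S,5R)-2,2-dimethyl-5-({[(trifluoromethyl)sulfonyl]oxy}methyl)-1,3-dioxolane-4-carboxylate | O=S(=O)(OC[C@H]1OC(C)(C)O[C@@H]1C(=O)OC)C(F)(F)F
F2 | step 10 | [(2Z,6E)-8-{[tert-butyl(dimethyl)silyl]oxy}-6-methylocta-2,6-dien-2-yl]lithium | CC(C)(C)[Si](C)(C)OC/C=C(\C)CC/C=C(\C)[Li]
F3 | step 10 | bromo[(2E,6E)-8-{[tert-butyl(dimethyl)silyl]oxy}-6-methylocta-2,6-dien-2-yl]magnesium | CC(C)(C)[Si](C)(C)OC/C=C(\C)CC/C=C(\C)[Mg]Br
F4 | step 10 | methyl (4S,5R)-5-[(2E,6E)-8-{[tert-butyl(dimethyl)silyl]oxy}-2,6-dimethylocta-2,6-dien-1-yl]-2,2-dimethyl-1,3-dioxolane-4-carboxylate | CC(C)(C)[Si](C)(C)OC/C=C(\C)CC/C=C(\C)C[C@H]1OC(C)(C)O[C@@H]1C(=O)OC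
F5 | step 10 | 1-[(4S,5R)-5-[(2E,6E)-8-{[tert-butyl(dimethyl)silyl]oxy}-2,6-dimethylocta-2,6-dien-1-yl]-2,2-dimethyl-1,3-dioxolan-4-yl]ethan-1-one | CC(C)(C)[Si](C)(C)OC/C=C(\C)CC/C=C(\C)C[C@H]1OC(C)(C)O[C@@H]1C(C)=O
F6 | step 12 | 2,6-dihydroxy-4-{[(2E,6E)-8-[(4R,5S)-5-(2-hydroxypropan-2-yl)-2,2-dimethyl-1,3-dioxolan-4-yl]-3,7-dimethylocta-2,6-dien-1-yl]oxy}benzaldehyde | C/C(=C\COc1cc(O)c(C=O)c(O)c1)CC/C=C(\C)C[C@H]1OC(C)(C)O[C@@H]1C(C)(C)O
F7 | step 12 | ethyl (2E)-3-(2,6-dihydroxy-4-{[(2E,6E)-8-[(4R,5S)-5-(2-hydroxypropan-2-yl)-2,2-dimethyl-1,3-dioxolan-4-yl]-3,7-dimethylocta-2,6-dien-1-yl]oxy}phenyl)prop-2-enoate | C/C(=C\COc1cc(O)c(/C=C/C(=O)OCC)c(O)c1)CC/C=C(\C)C[C@H]1OC(C)(C)O[C@@H]1C(C)(C)O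
F8 | step 12 | ethyl (2Z)-3-(2,6-dihydroxy-4-{[(2E,6E)-8-[(4R,5S)-5-(2-hydroxypropan-2-yl)-2,2-dimethyl-1,3-dioxolan-4-yl]-3,7-dimethylocta-2,6-dien-1-yl]oxy}phenyl)prop-2-enoate | C/C(=C\COc1cc(O)c(/C=C\C(=O)OCC)c(O)c1)CC/C=C(\C)C[C@H]1OC(C)(C)O[C@@H]1C(C)(C)O
F9 | step 6 | tert-butyl(dimethyl){[(2E)-3-methyl-7-(trimethylsilyl)hept-2-en-6-yn-1-yl]oxy}silane | CC(C)(C)[Si](C)(C)OC/C=C(\C)CCC#C[Si](C)(C)C
F10 | step 6 | [(1E,5E)-7-{[tert-butyl(dimethyl)silyl]oxy}-5-methyl-1-(trimethylsilyl)hepta-1,5-dien-1-yl]bis(2-methylpropyl)alumane | CC(C)(C)[Si](C)(C)OC/C=C(\C)CC/C=C(\[Al](CC(C)C)CC(C)C)[Si](C)(C)C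
F11 | step 6 | lithium [(1E,5E)-7-{[tert-butyl(dimethyl)silyl]oxy}-5-methyl-1-(trimethylsilyl)hepta-1,5-dien-1-yl](methyl)bis(2-methylpropyl)aluminate | [Li+].CC(C)(C)[Si](C)(C)OC/C=C(\C)CC/C=C(\[Al-](C)(CC(C)C)CC(C)C)[Si](C)(C)C
F12 | step 6 | tert-butyl(dimethyl){[(2E,6E)-3-methyl-7-(trimethylsilyl)octa-2,6-dien-1-yl]oxy}silane | CC(C)(C)[Si](C)(C)OC/C=C(\C)CC/C=C(\C)[Si](C)(C)C
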